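Early in the larch flask there is no intermediate yet, and on the list of suspects target forms from intermediate under free catalyst, so the catalyst starts at full strength with nothing yet to work on.

| flask | starting material | free catalyst | remark | time |
|---|---|---|---|---|
| larch | 33 mM | 0.17 mM | the very flask that is asked about, followed so far |  |
| birch | 33 mM | 0.085 mM | run made earlier |  |
| flask | 33 mM | 0.17 mM |  | 4.0 h |

| run | time / min | target / % |
|---|---|---|
| larch | 20.0 | 6.3 |
| larch | 60.0 | 14.2 |
| larch | 120 | 22.0 |
| larch | 180 | 20.3 |
| larch | 240 | 23.1 |
| birch | 1.00 | 0 |
| birch | 2.00 | 0 |
| birch | 3.00 | 0 |
| birch | 6.00 | 1.1 |
| birch | 12.0 | 0.7 |

(scatter of a reading: 1 percentage point)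

- removed target is counted in
- the numbers in the tables scatter with a standard deviation of 1 percentage point
- on the list of suspects stand: free catalyst + intermediate -> free catalyst + target; free catalyst -> spent catalyst; starting material -> intermediate; starting material <-> dormant form
- additions bring no volume worth counting

- zeta: at 4.0 h add free catalyst, 100% of the amount charged, then wait 8.0 h
- epsilon: change nothing and wait 8.0 h more
- theta: at 4.0 h add starting material, 50.0% of the amount charged, then wait 8.0 h
- delta: at 4.0 h take out 90% of the target then present, then wait 8.0 h

* target, in percent of the starting material first charged, at 4.0 h
* the remedy with the largest gain of target, or "none" below 2 percentage points (zeta / epsilon / theta / delta / none)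
* target present, with what was taken out counted in, in percent of the starting material first charged, after zeta
* target present, with what was taken out counted in, in percent of the starting material first charged, after theta

From 120 min on, the larch readings stayed flat within the scatter, and I took their mean, 21.8%, as the value now. I called the pool the part of the charge that is not target. Under catalyst, intermediate falls pseudo-first-order, so I reckoned in the catalyst dose L, the natural logarithm of the pool share before a charge's working life over the share after it. Doses add, and a dose goes with the amount of catalyst. For the larch flask, L = 0.246.

I took two extremes. If the whole pool had been intermediate from the first minute, the first charge's full dose would be L, and a second charge would bring the total to 38.8%. If the first charge had nearly died before most of the pool became intermediate, L would hide a far larger dose, and a second charge would convert the pool completely. Intermediate is not charged, so the real flask stands above the first extreme. How far above, the readings did not tell me, as target at 6.3% at 20.0 min fits either extreme. I therefore assumed that intermediate forms on the same clock as the catalyst dies, which makes a full dose 2L. Zeta then reaches 3L, or 52.2%, and the other remedies stay at 21.8%, as none adds free catalyst.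

The forecast gave 22%, zeta as best, 44% after zeta and 22.2% after theta, saying: “Extra starting material, waiting or removing target gain nothing, because the catalyst is dead.”

The flask gave 22.0%, zeta as best with a gain of 34 percentage points, 56.1% after zeta and 22.0% after theta.

    free catalyst + intermediate → free catalyst + target (k = 95.0 /M/min)
    free catalyst → spent catalyst (k = 0.0280 /min)
    starting material → intermediate (k = 0.0410 /min)
    starting material ⇌ dormant form (K = 0.800, k = 0.250 /min)

Zeta took the flask's unconverted share from 78.0% to 43.9%, a dose of 0.575, which is 2.34 times L. For the neighbour charged with 0.10 mM of free catalyst, L scales to 0.145, which reckons 13.5% target at 240 min. That neighbour gave 13.9%.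

All runs were generated by integration for an exercise; the scatter is artificial.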